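(All runs were computed with made-up constants, and the scatter is random.)

The alpha flask sent more of its G down the Q route than the beta flask: Q and Z together stand at 34.5% against 14.0% at the last readings, and alpha held 4.00 times beta's J.

| flask | G | J | temperature | remark | time |
|---|---|---|---|---|---|
| beta | 11 mM | 2 equiv | 94 °C | run made earlier |  |
| alpha | 44 mM | 2 equiv | 102 °C | run made earlier |  |
| autumn | 22 mM | 2.00 equiv | 105 °C |  | 2.0 d |
| dawn | 22 mM | 2.00 equiv | 90 °C |  | 2.0 d |

| run | time / h | Q / % | G / % | X / % | E / % | Z / % | L / % |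
|---|---|---|---|---|---|---|---|
| beta | 3.00 | 6.0 | 61.1 | 0.2 | 30.0 | 0.3 | 2.5 |
| beta | 6.00 | 8.9 | 37.2 | 0 | 44.2 | 0.3 | 8.2 |
| beta | 10.0 | 11.5 | 19.3 | 0.5 | 48.9 | 0 | 16.1 |
| beta | 20.0 | 12.3 | 3.9 | 2.1 | 40.1 | 1.5 | 35.8 |
| beta | 40.0 | 11.5 | 0.3 | 4.7 | 20.0 | 2.5 | 55.0 |
| alpha | 1.50 | 18.9 | 48.3 | 0.2 | 22.7 | 0.5 | 8.3 |
| alpha | 3.00 | 25.8 | 23.6 | 0.5 | 24.9 | 2.6 | 19.6 |
| alpha | 6.00 | 27.6 | 6.8 | 2.4 | 16.9 | 5.3 | 36.7 |
| alpha | 12.0 | 24.1 | 0.5 | 5.4 | 5.8 | 10.1 | 50.0 |
| alpha | 20.0 | 20.6 | 0 | 7.7 | 1.3 | 13.9 | 54.4 |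

(standard deviation of a reading: 0.3 percentage points)

* which of these there is most of at the end, counted by the G in it, autumn (X / E / Q / Z / L)
* which of these there is most of at the end, counted by the G in it, dawn (X / E / Q / Z / L)
* the largest of these amounts at the end, in percent of the G charged, autumn
* the largest of these amounts at the end, in percent of the G charged, dawn

- the analysis behind the earlier runs scatters by 0.3 percentage points, standard deviation
- candidate steps: G -> E; G + J -> Q; J + E -> L; J + E -> D; J + Q -> Z; J + D -> X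

Take alpha's last reading and divide L by the charge less Q, Z, E and G. This gives 0.847, the L share, a selectivity of E; beta's last reading gives 0.837.

Now reckon the Q route. Turn each share into odds against the E route. G + J to Q uses J and G to E does not, so scale the odds to the J of autumn and dawn: 0.326 at 94 °C and 0.263 at 102 °C. Run that trend on in temperature, and the Q route takes 19.6% in autumn and 26.6% at dawn.

With E used up, the L share would give 68.1% and 62.2%, but beta's last reading still shows 20.0% of E, and that is the weak link. Read E's half-life under J (pseudo-first-order) from its fall in each run and scale it the same way: 9.96 h and 7.78 h. The trend gives 7.09 h for autumn and 11.3 h for dawn. Start the clock at beta's highest reading of E, taken over to both flasks as a rough start. On this reckoning autumn keeps 1.19% of E and dawn 4.73%. So I commit to L at 67.1% in autumn and 58.2% at dawn.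

The forecast named L at 67% for autumn and L at 54% for dawn, and said of dawn “About 10% of E remains at 48 h”; its dawn figure stands lower than mine.

The flask gives L at 67.3% in autumn and L at 54.4% at dawn, with 9.64% of E standing in dawn against my 4.73%.

    G → E (k = 0.0940 h⁻¹, Ea = 111 kJ mol⁻¹)
    G + J → Q (k = 0.810 M⁻¹ h⁻¹, Ea = 98.0 kJ mol⁻¹)
    J + E → L (k = 1.70 M⁻¹ h⁻¹, Ea = 93.0 kJ mol⁻¹)
    J + E → D (k = 0.350 M⁻¹ h⁻¹, Ea = 74.0 kJ mol⁻¹)
    J + Q → Z (k = 0.250 M⁻¹ h⁻¹, Ea = 90.0 kJ mol⁻¹)
    J + D → X (k = 1.50 M⁻¹ h⁻¹, Ea = 70.0 kJ mol⁻¹)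
    (constants at 90 °C)

Autumn has come to rest as far as L goes: 67.4% stands at 20.0 d, though its Q still falls from 9.86% to 0.0463% and Z rises from 11.9% to 21.7%. Dawn has not come to rest. Apply the L share to its remaining E and add that to its L, which gives 62.6%; at 20.0 d dawn stands at 62.7%.

Now take the neighbour of autumn with 0.500 equiv of J. Each G past E costs one J on the way to L and two on the way to X, so if the reckoning sends none to Q, the L share gives an estimate of 36.8% of L. That flask holds 36.0%, with 1.29% of its J left and 52.1% of E standing.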